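## The problem

The target (34) is one cyclopentane with two arms on adjacent ring carbons. Ca carries a methyl group and a CH2–C(=O) arm that continues through a CH2, an E-trisubstituted alkene and a benzylic CH2 to a 5-hydroxy-2-methoxy-3-methylphenyl ring. Cb carries a methyl group and a 4-methylpent-3-enoyl group. Ca and Cb are both quaternary, both R, with cis methyl groups, and they are the only stereocentres. Neither can be corrected once made, so one must be set absolutely and the other relative to it, most safely by delivering the Cb substituent from a tether anchored on Ca. Both ketones are β,γ-unsaturated, the chain alkene is also skipped relative to the arene, and acid, base or Lewis acid would move either alkene into conjugation, so both carbonyls must stay masked until the end. The arene is a hydroquinone monomethyl ether whose free phenol would be oxidised to a quinone by the oxidant needed for the carbinols, so it is unmasked last. The Cb carbonyl carbon is neopentyl and prenyl-metal reagents would attack it through their γ-carbon, so the prenyl group needs an indirect entry. The enabling feature is the chain alkene: its inner carbon bears CH3 and a CH2, its outer carbon bears H and the benzylic CH2, which is the pattern left by syn addition of methyl–metal across a terminal alkyne followed by benzylation at the metal-bearing carbon.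

## Retrosynthesis

**Unmasking (34 ⇐ 33 ⇐ 32 ⇐ 31).** No skeletal bond is cut. The phenol is carried as its tert-butyldimethylsilyl ether (33) and both ketones as triethylsilyl-protected carbinols (31). Triethylsilyl on the carbinols and tert-butyldimethylsilyl on the phenol allow mild acid to free the carbinols (32) while the aryl ether stays. The forward steps must oxidise two homoallylic alcohols and cleave an aryl silyl ether without alkene migration.

**Key cut (31 ⇒ 20 + 29 + 28).** The alkene–CH3 and alkene–CH2Ar bonds are cut together, leading to terminal alkyne 20, trimethylaluminium 29 and benzylic chloride 28. The neighbouring cuts are weaker: olefination gives poor E control for a trisubstituted alkene, aryl-metal plus allylic electrophile raises SN2/SN2′ and geometry problems, and enolate chemistry at the chain ketone exposes the skipped enone early. The precursor 20 has no alkene geometry to control and no arene. The forward reaction must place methyl on the internal alkyne carbon, add syn, couple with retention, and leave the prenyl alkene and the silyl ethers alone.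

**Alkyne arm (20 ⇐ 19 ⇒ 17 + 18).** The bond between the chain carbinol carbon and the propargylic CH2 is cut. Lactol 17 serves as the aldehyde, and propargyl bromide 18 with zinc as the nucleophile. The lactol hides the neopentyl carbinol and the aldehyde in one ring, so one silylation of diol 19 protects both hydroxyls. The forward reaction must favour the homopropargylic over the allenic product.

**Prenyl arm (17 ⇐ 16 ⇐ 15 ⇒ 13).** The carbinol–CH2 bond at Cb is cut to aldehyde acid 13 and an allyl nucleophile. The allyl group is converted to prenyl by cross-metathesis (15 to 16), which avoids γ-attack of prenyl-metal reagents. The hydroxy acid closes to cis-fused δ-lactone 15, which protects the carbinol and sets the Ca arm at the oxidation level needed for half-reduction to 17. The precursor 13 holds both quaternary carbons with one-carbon and two-carbon stubs.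

**Ring cleavage (13 ⇐ 11 ⇐ 9).** The C2=C3 bond of silyl enol ether 11 is cut by ozonolysis, giving the formyl group on Cb and the acetic acid arm on Ca. 11 arises from tricyclic cyclopropyl ketone 9 by dissolving-metal opening with enolate trapping. The ketone of 11, if ever set free, is meso, so the enolate must be trapped as formed and never protonated.

**Second quaternary carbon (9 ⇐ 8 ⇐ 6).** The Cb–C bond is cut with a sacrificial cyclopropane bond, leading to diazoketone 8 and acid 6. The three-atom tether on Ca can reach only one alkene face, so Cb is set cis by construction. Intermolecular addition of a one-carbon unit to the trisubstituted alkene would have neither regio- nor facial control.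

**First quaternary carbon (6 ⇐ 3 ⇐ 2 ⇐ 1).** The Ca–CH2 bond is cut by a [3,3] shift back to allylic acetate 3. The carbinol of 2 comes from enone 1 by catalytic asymmetric reduction. A C–O stereocentre made by a reliable reduction is traded for the all-carbon centre.

**Arene (28 ⇐ 26 ⇐ 25 ⇐ 24 ⇐ 22 ⇐ 21).** The benzylic C–Cl bond and the aryl C5–O bond are cut. In 22 the only C–H without an ortho substituent is C5, so sterically governed C–H borylation and oxidation place the oxygen without directing-group work. 21 is a commodity chemical.

## Roads not taken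

**Alternative 1:** Weiss–Cook diquinane from a 1,2-diketone.
- Cut: one ring bond and one arm bond at each quaternary carbon, tracing both methyl-bearing carbons to butane-2,3-dione A1.
- Forward: A1 condenses with two molecules of dimethyl 3-oxopentanedioate A2 in buffered water to cis-fused tetraester A3. Hydrolysis and decarboxylation give dione A4.
- Merits: both quaternary carbons and their cis relationship from commodity chemicals, on any scale, without diazo compounds or dissolving metal.
- Weak points: A4 is achiral and has one carbonyl too many. One ketone must be removed (statistical monoketalisation, Wolff–Kishner reduction, deprotection) to reach meso ketone A5. Only then can a chiral lithium amide select between enantiotopic CH2 groups to give 11.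
- Comparison: to 11 this takes about six steps, the same as steps 1–6 here, and it is cheaper and easier to scale, which is a real advantage. The chosen route sets configuration catalytically in step 1 and relays it through stereospecific events. A5 would be desymmetrised late by a stoichiometric chiral base, with an enantiomer ratio no later step can upgrade. That desymmetrisation is kept as the fallback for step 6. This road does nothing for the E-alkene.

**Alternative 2:** De Mayo photocycloaddition.
- Cut: the Ca–CH2 and Cb–acyl bonds together as a [2+2] disconnection across 1,2-dimethylcyclopentene A7.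
- Forward: irradiation of the appropriate enantiomer of chiral dioxinone A6 with A7 gives photoadduct A8. Retro-aldol opening of the cyclobutane would release keto acid A9.
- Merits: both quaternary carbons and both arms in two steps. The alkene is symmetric, so there is no regiochemistry question. Cis fusion forces cis methyls. Cb arrives already as a ketone.
- Weak points: the cycloaddition joins three fully substituted carbons in one four-membered ring. Absolute configuration depends on the facial bias of one remote acetal centre. The methyl ketone of A9 must then be extended at its methyl group by a 2-methylprop-1-enyl unit without conjugation, which is harder than allylating an aldehyde.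
- Comparison: it is clearly shorter to the core (two or three steps to A9 against seven to 13). The chosen route offers predictable absolute control and a Cb aldehyde that takes the prenyl precursor by simple addition. The E-alkene problem is untouched.

**Alternative 3:** Asymmetric Pauson–Khand reaction.
- Cut: the Ca–Cb ring bond and the CH2–carbonyl bond of the Ca arm, leading to enyne A10.
- Forward: a rhodium–bisphosphine-catalysed carbonylative cyclisation of A10 gives bicyclic enone A11 with Ca set. Conjugate addition of a methyl cuprate at the ring-fusion carbon with silyl trapping would make Cb and give 11 directly.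
- Merits: catalytic asymmetric and the shortest, about three steps to 11 against six here.
- Weak points: the substrate combines an all-carbon tether without geminal substituents, a terminal alkyne and a 1,1-disubstituted alkene. Each lowers rate and enantioselectivity in such cyclisations, and the enantio-determining step makes the quaternary carbon. The cuprate must then build a second quaternary carbon beside the first.
- Comparison: it is better in step count. The chosen route uses a well-behaved ketone reduction and two geometrically constrained relays, at the cost of three more steps and a diazoketone. The E-alkene problem is untouched.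

Key step: step 18

Assumption: the carbinol carbons made in steps 8 and 11 are formed without control and both are oxidised in step 20; compounds 14–17, 19, 20 and 30–32 (and F1, F7, F8) are carried as epimer mixtures there and written without descriptors at those carbons (17 also at its lactol carbon), while Ca and Cb are fully defined.

## Route

Step 1
Reactants: 1 2,3-dimethylcyclopent-2-en-1-one
Product: 2 (R)-2,3-dimethylcyclopent-2-en-1-ol
Conditions: (S)-2-methyl-CBS-oxazaborolidine (10 mol%), BH3·SMe2, THF, −20 °C; MeOH
Reagents that add atoms: none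
Why: Corey–Bakshi–Shibata reduction; the alkenyl arm with its α-methyl group acts as the large substituent, so the (S)-catalyst should deliver hydride to give the (R)-carbinol, and only 1,2-reduction is expected.

Step 2
Reactants: 2 (R)-2,3-dimethylcyclopent-2-en-1-ol
Product: 3 (R)-2,3-dimethylcyclopent-2-en-1-yl acetate
Conditions: Ac2O, Et3N, DMAP (cat.), CH2Cl2, 0 °C
Reagents that add atoms: acetic anhydride, CC(=O)OC(C)=O
Why: DMAP-catalysed acylation under basic conditions, which avoids ionisation of the tertiary-allylic system; the stereocentre is untouched.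

Step 3
Reactants: 3 (R)-2,3-dimethylcyclopent-2-en-1-yl acetate
Product: 6 2-[(1R)-1,2-dimethylcyclopent-2-en-1-yl]acetic acid, via ketene silyl acetal 4 (not isolated), via trimethylsilyl ester 5 (not isolated)
Conditions: LiN(iPr)2, THF, −78 °C; Me3SiCl/Et3N; −78 → 60 °C; aq. HCl
Reagents that add atoms: chlorotrimethylsilane, C[Si](C)(C)Cl (silicon in 4 and 5 only)
Why: Ireland–Claisen rearrangement; the [3,3] shift is suprafacial, so the new Ca–CH2 bond forms on the ring face that held the oxygen and the carbinol configuration is transferred to the quaternary carbon Ca.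

Step 4
Reactants: 6 2-[(1R)-1,2-dimethylcyclopent-2-en-1-yl]acetic acid
Product: 8 1-diazo-3-[(1R)-1,2-dimethylcyclopent-2-en-1-yl]propan-2-one, via acid chloride 7 (not isolated)
Conditions: (COCl)2, DMF (cat.), CH2Cl2, 0 → 23 °C; then CH2N2 (excess), Et2O, 0 °C
Reagents that add atoms: oxalyl chloride, O=C(Cl)C(=O)Cl (chlorine in 7 only); diazomethane, C=[N+]=[N-]
Why: Standard acylation of diazomethane by an acid chloride; a second equivalent of diazomethane takes up the HCl so the diazoketone survives.

Step 5
Reactants: 8 1-diazo-3-[(1R)-1,2-dimethylcyclopent-2-en-1-yl]propan-2-one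
Product: 9 (1S,2R,5R,8S)-1,5-dimethyltricyclo[3.3.0.0(2,8)]octan-3-one
Conditions: Cu(acac)2 (5 mol%), toluene, 90 °C, slow addition
Reagents that add atoms: none
Why: Intramolecular copper-carbene cyclopropanation of a γ,δ-unsaturated diazoketone, the classic entry to bicyclo[3.1.0]hexan-2-ones; the three-atom tether on Ca reaches only the alkene face it sits on, so the new bond at Cb is cis to the Ca arm and the methyl groups end up cis.

Step 6
Reactants: 9 (1S,2R,5R,8S)-1,5-dimethyltricyclo[3.3.0.0(2,8)]octan-3-one
Product: 11 trimethyl{[(1S,5R)-1,5-dimethylbicyclo[3.3.0]oct-2-en-3-yl]oxy}silane, via lithium enolate 10 (not isolated)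
Conditions: Li, NH3(l)/THF, −78 °C; NH3 evaporated; Me3SiCl/Et3N, THF, −78 → 0 °C
Reagents that add atoms: lithium, [Li] (in 10 only); chlorotrimethylsilane, C[Si](C)(C)Cl
Why: Dissolving-metal opening of a cyclopropyl ketone breaks the external C2–C8 bond, which overlaps best with the carbonyl π system; C8 is protonated by ammonia and the enolate forms only toward Cb. Silylation of this regiodefined enolate keeps the two ring halves distinct, so the meso ketone is never formed.

Step 7
Reactants: 11 trimethyl{[(1S,5R)-1,5-dimethylbicyclo[3.3.0]oct-2-en-3-yl]oxy}silane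
Product: 13 2-[(1R,2R)-2-formyl-1,2-dimethylcyclopentyl]acetic acid, via silyl ester aldehyde 12 (not isolated)
Conditions: O3, CH2Cl2, −78 °C; Me2S, −78 → 23 °C; aq. work-up
Reagents that add atoms: ozone, [O-][O+]=O
Why: Ozonolysis of a silyl enol ether cleaves C2=C3 to an aldehyde on Cb and a silyl ester, hydrolysed to the acid, on the Ca arm; the aldehyde has no α-hydrogen, so neither quaternary carbon is at risk.

Step 8
Reactants: 13 2-[(1R,2R)-2-formyl-1,2-dimethylcyclopentyl]acetic acid
Product: 15 (4aR,7aR)-4a,7a-dimethyl-1-(prop-2-en-1-yl)hexahydrocyclopenta[c]pyran-3(1H)-one, via hydroxy acid 14 (not isolated)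
Conditions: CH2=CHCH2MgBr (2.5 equiv), THF, −78 → 0 °C; aq. HCl; TsOH·H2O (cat.), CH2Cl2, 23 °C
Reagents that add atoms: allylmagnesium bromide, C=CC[Mg]Br
Why: Grignard addition to the non-enolisable neopentyl aldehyde after deprotonation of the acid (13 may sit partly as its cyclic hydroxy-lactone tautomer, which opens on deprotonation). Acid then closes the cis-fused six-membered lactone, which protects the new carbinol; its configuration is not controlled and is erased in step 20.

Step 9
Reactants: 15 (4aR,7aR)-4a,7a-dimethyl-1-(prop-2-en-1-yl)hexahydrocyclopenta[c]pyran-3(1H)-one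
Product: 16 (4aR,7aR)-4a,7a-dimethyl-1-(3-methylbut-2-en-1-yl)hexahydrocyclopenta[c]pyran-3(1H)-one
Conditions: 2-methylbut-2-ene (excess), second-generation Grubbs catalyst RuCl2(=CHPh)(PCy3)(H2IMes) (5 mol%), CH2Cl2, 40 °C
Reagents that add atoms: 2-methylbut-2-ene, CC=C(C)C
Why: Olefin cross-metathesis converts the terminal vinyl group into the trisubstituted prenyl terminus with loss of propene; it is done before any alkyne is present, so enyne metathesis cannot interfere.

Step 10
Reactants: 16 (4aR,7aR)-4a,7a-dimethyl-1-(3-methylbut-2-en-1-yl)hexahydrocyclopenta[c]pyran-3(1H)-one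
Product: 17 (4aR,7aR)-4a,7a-dimethyl-1-(3-methylbut-2-en-1-yl)octahydrocyclopenta[c]pyran-3-ol
Conditions: iBu2AlH, CH2Cl2, −78 °C; aq. KNaC4H4O6
Reagents that add atoms: none
Why: Half-reduction of a δ-lactone; the tetrahedral aluminate is stable at −78 °C and gives the lactol on work-up.

Step 11
Reactants: 17 (4aR,7aR)-4a,7a-dimethyl-1-(3-methylbut-2-en-1-yl)octahydrocyclopenta[c]pyran-3-ol; 18 3-bromoprop-1-yne
Product: 19 1-[(1R,2R)-2-(1-hydroxy-4-methylpent-3-en-1-yl)-1,2-dimethylcyclopentyl]pent-4-yn-2-ol
Conditions: 18 (4 equiv), Zn dust, THF, 0 °C; then 17, 0 → 23 °C; aq. NH4Cl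
Reagents that add atoms: 3-bromoprop-1-yne (reactant 18), C#CCBr
Why: Barbier-type propargylation; one equivalent of the allenylzinc bromide deprotonates the lactol, whose open hydroxy-aldehyde form is then attacked through an SE2′ transition state to give the homopropargylic alcohol. The new carbinol is uncontrolled and is erased in step 20.

Step 12
Reactants: 19 1-[(1R,2R)-2-(1-hydroxy-4-methylpent-3-en-1-yl)-1,2-dimethylcyclopentyl]pent-4-yn-2-ol
Product: 20 4-(triethylsilyloxy)-5-{(1R,2R)-1,2-dimethyl-2-[4-methyl-1-(triethylsilyloxy)pent-3-en-1-yl]cyclopentyl}pent-1-yne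
Conditions: Et3SiOTf (3 equiv), 2,6-lutidine, CH2Cl2, −78 → 0 °C
Reagents that add atoms: triethylsilyl trifluoromethanesulfonate, CC[Si](CC)(CC)OS(=O)(=O)C(F)(F)F
Why: The silyl triflate is reactive enough for the neopentyl carbinol; triethylsilyl is chosen because it can later be removed by mild acid while the aryl tert-butyldimethylsilyl ether stays.

Step 13
Reactants: 21 2-hydroxy-3-methylbenzoic acid
Product: 22 methyl 2-methoxy-3-methylbenzoate
Conditions: MeI (3 equiv), K2CO3, DMF, 50 °C
Reagents that add atoms: iodomethane, CI
Why: Double O-methylation (Williamson ether synthesis and carboxylate alkylation) of a salicylic acid.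

Step 14
Reactants: 22 methyl 2-methoxy-3-methylbenzoate
Product: 24 methyl 5-hydroxy-2-methoxy-3-methylbenzoate, via arylboronate 23 (not isolated)
Conditions: [Ir(OMe)(cod)]2 (1.5 mol%), 4,4'-di-tert-butyl-2,2'-bipyridine (3 mol%), B2pin2 (1.0 equiv), THF, 80 °C; then Oxone (2KHSO5·KHSO4·K2SO4), acetone/H2O, 23 °C
Reagents that add atoms: bis(pinacolato)diboron, CC1(C)OB(OC1(C)C)B1OC(C)(C)C(C)(C)O1 (boron in 23 only); potassium peroxymonosulfate, [K+].[O-]S(=O)(=O)OO
Why: Iridium-catalysed arene C–H borylation is governed by sterics, and C5–H is the only ring hydrogen without an ortho substituent; oxidation of the arylboronate in the same flask gives the phenol para to the methoxy group.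

Step 15
Reactants: 24 methyl 5-hydroxy-2-methoxy-3-methylbenzoate
Product: 25 methyl 5-[(tert-butyldimethylsilyl)oxy]-2-methoxy-3-methylbenzoate
Conditions: tBuMe2SiCl, imidazole, DMF, 23 °C
Reagents that add atoms: tert-butylchlorodimethylsilane, CC(C)(C)[Si](C)(C)Cl
Why: Standard silylation of an unhindered phenol.

Step 16
Reactants: 25 methyl 5-[(tert-butyldimethylsilyl)oxy]-2-methoxy-3-methylbenzoate
Product: 26 {5-[(tert-butyldimethylsilyl)oxy]-2-methoxy-3-methylphenyl}methanol
Conditions: iBu2AlH (2.5 equiv), CH2Cl2, −78 → 0 °C; aq. KNaC4H4O6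
Reagents that add atoms: none
Why: Hydride reduction of the ester to the benzylic alcohol; the aryl silyl ether is stable to the aluminium hydride at low temperature.

Step 17
Reactants: 26 {5-[(tert-butyldimethylsilyl)oxy]-2-methoxy-3-methylphenyl}methanol
Product: 28 tert-butyl[3-(chloromethyl)-4-methoxy-5-methylphenoxy]dimethylsilane, via benzylic mesylate 27 (not isolated)
Conditions: MeSO2Cl, Et3N, CH2Cl2, 0 °C; then LiCl, DMF, 0 → 23 °C
Reagents that add atoms: methanesulfonyl chloride, CS(=O)(=O)Cl (in 27 only); lithium chloride, [Li+].[Cl-]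
Why: Sulfonylation and SN2 displacement by chloride under non-acidic conditions, which spare the aryl silyl ether; the chloride is used fresh.

Step 18
Reactants: 20 4-(triethylsilyloxy)-5-{(1R,2R)-1,2-dimethyl-2-[4-methyl-1-(triethylsilyloxy)pent-3-en-1-yl]cyclopentyl}pent-1-yne; 29 trimethylaluminium; 28 tert-butyl[3-(chloromethyl)-4-methoxy-5-methylphenoxy]dimethylsilane
Product: 31 tert-butyl{3-[(2E)-6-{(1R,2R)-1,2-dimethyl-2-[4-methyl-1-(triethylsilyloxy)pent-3-en-1-yl]cyclopentyl}-3-methyl-5-(triethylsilyloxy)hex-2-en-1-yl]-4-methoxy-5-methylphenoxy}dimethylsilane, via alkenylalane 30 (not isolated)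
Conditions: 29 (2.5 equiv), Cp2ZrCl2 (0.25 equiv), ClCH2CH2Cl, 0 → 23 °C; volatiles removed in vacuo; then 28, Pd(PPh3)4 (5 mol%), THF, 23 → 45 °C
Reagents that add atoms: trimethylaluminium (reactant 29), C[Al](C)C
Why: Cp2ZrCl2 and AlMe3 form a methylzirconium–aluminium species that adds methyl and metal syn across the terminal alkyne of 20, methyl to the internal carbon, giving the (E)-alkenyl(dimethyl)alane 30. Zerovalent palladium from Pd(PPh3)4 inserts into the benzylic C–Cl bond of 28, the alkenyl group passes from aluminium to palladium, and reductive elimination forms the alkene–CH2Ar bond with retention, so the alkene–CH3 and alkene–CH2Ar bonds are both made in one flask. The closest known reaction type is zirconium-catalysed methylalumination of terminal alkynes followed by palladium- or nickel-catalysed benzylation of the alkenylalane. No ring is closed and no stereocentre is created; the only element set is the E geometry, which follows from syn addition and stereoretentive coupling. The step needs aluminium on the terminal carbon (inherent to a terminal alkyne with an unbranched propargylic CH2), reaction at the alkyne but not at the trisubstituted prenyl alkene (which does not carbometalate under these conditions), and no methyl transfer to the benzylpalladium species (excess AlMe3 is stripped before 28 is added). Because both carbinols are silylated, no acidic proton destroys the alane and no ketone is present to draw the new alkene into conjugation.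

Step 19
Reactants: 31 tert-butyl{3-[(2E)-6-{(1R,2R)-1,2-dimethyl-2-[4-methyl-1-(triethylsilyloxy)pent-3-en-1-yl]cyclopentyl}-3-methyl-5-(triethylsilyloxy)hex-2-en-1-yl]-4-methoxy-5-methylphenoxy}dimethylsilane
Product: 32 (4E)-6-{5-[(tert-butyldimethylsilyl)oxy]-2-methoxy-3-methylphenyl}-1-[(1R,2R)-2-(1-hydroxy-4-methylpent-3-en-1-yl)-1,2-dimethylcyclopentyl]-4-methylhex-4-en-2-ol
Conditions: PPTS (0.3 equiv), MeOH/CH2Cl2, 0 → 23 °C
Reagents that add atoms: none
Why: Acid-catalysed methanolysis removes alkyl triethylsilyl ethers far faster than an aryl tert-butyldimethylsilyl ether, which is labile to base and fluoride but not to mild acid; no ketone is present yet, so the alkenes cannot conjugate.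

Step 20
Reactants: 32 (4E)-6-{5-[(tert-butyldimethylsilyl)oxy]-2-methoxy-3-methylphenyl}-1-[(1R,2R)-2-(1-hydroxy-4-methylpent-3-en-1-yl)-1,2-dimethylcyclopentyl]-4-methylhex-4-en-2-ol
Product: 33 (4E)-6-{5-[(tert-butyldimethylsilyl)oxy]-2-methoxy-3-methylphenyl}-1-[(1R,2R)-1,2-dimethyl-2-(4-methylpent-3-enoyl)cyclopentyl]-4-methylhex-4-en-2-one
Conditions: Dess–Martin periodinane (3 equiv), NaHCO3, CH2Cl2, 0 → 23 °C; aq. Na2S2O3/NaHCO3
Reagents that add atoms: none
Why: Buffered Dess–Martin oxidation converts homoallylic alcohols into β,γ-unsaturated ketones under near-neutral conditions that do not move the alkenes; both carbinol epimer sets converge, and the masked phenol cannot be oxidised to a quinone.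

Step 21
Reactants: 33 (4E)-6-{5-[(tert-butyldimethylsilyl)oxy]-2-methoxy-3-methylphenyl}-1-[(1R,2R)-1,2-dimethyl-2-(4-methylpent-3-enoyl)cyclopentyl]-4-methylhex-4-en-2-one
Product: 34 (4E)-1-[(1R,2R)-1,2-dimethyl-2-(4-methylpent-3-enoyl)cyclopentyl]-6-(5-hydroxy-2-methoxy-3-methylphenyl)-4-methylhex-4-en-2-one
Conditions: nBu4NF (1.2 equiv), AcOH (1.5 equiv), THF, 0 °C
Reagents that add atoms: none
Why: Aryl silyl ethers are cleaved by fluoride within minutes at 0 °C; acetic acid protonates the phenoxide as it forms, keeping the medium too weakly basic to enolise the skipped enones.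

## Compound list

1 | 2,3-dimethylcyclopent-2-en-1-one | CC1=C(C)C(=O)CC1 | starting material
2 | (R)-2,3-dimethylcyclopent-2-en-1-ol | O[C@@H]1CCC(C)=C1C | intermediate
3 | (R)-2,3-dimethylcyclopent-2-en-1-yl acetate | CC(=O)O[C@@H]1CCC(C)=C1C | intermediate
4 | trimethyl({1-[(1R)-2,3-dimethylcyclopent-2-en-1-yl]oxyethenyl}oxy)silane | C=C(O[Si](C)(C)C)O[C@@H]1CCC(C)=C1C | intermediate (not isolated)
5 | trimethylsilyl 2-[(1R)-1,2-dimethylcyclopent-2-en-1-yl]acetate | C[Si](C)(C)OC(=O)C[C@@]1(C)CCC=C1C | intermediate (not isolated)
6 | 2-[(1R)-1,2-dimethylcyclopent-2-en-1-yl]acetic acid | OC(=O)C[C@@]1(C)CCC=C1C | intermediate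
7 | 2-[(1R)-1,2-dimethylcyclopent-2-en-1-yl]acetyl chloride | ClC(=O)C[C@@]1(C)CCC=C1C | intermediate (not isolated)
8 | 1-diazo-3-[(1R)-1,2-dimethylcyclopent-2-en-1-yl]propan-2-one | [N-]=[N+]=CC(=O)C[C@@]1(C)CCC=C1C | intermediate
9 | (1S,2R,5R,8S)-1,5-dimethyltricyclo[3.3.0.0(2,8)]octan-3-one | O=C1C[C@@]2(C)CC[C@H]3[C@@H]1[C@@]23C | intermediate
10 | lithium (1S,5R)-1,5-dimethylbicyclo[3.3.0]oct-2-en-3-olate | [Li]OC1=C[C@]2(C)CCC[C@]2(C)C1 | intermediate (not isolated)
11 | trimethyl{[(1S,5R)-1,5-dimethylbicyclo[3.3.0]oct-2-en-3-yl]oxy}silane | C[Si](C)(C)OC1=C[C@]2(C)CCC[C@]2(C)C1 | intermediate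
12 | trimethylsilyl 2-[(1R,2R)-2-formyl-1,2-dimethylcyclopentyl]acetate | C[Si](C)(C)OC(=O)C[C@@]1(C)CCC[C@@]1(C)C=O | intermediate (not isolated)
13 | 2-[(1R,2R)-2-formyl-1,2-dimethylcyclopentyl]acetic acid | OC(=O)C[C@@]1(C)CCC[C@@]1(C)C=O | intermediate
14 | 2-[(1R,2R)-2-(1-hydroxybut-3-en-1-yl)-1,2-dimethylcyclopentyl]acetic acid (carbinol epimers) | OC(=O)C[C@@]1(C)CCC[C@@]1(C)C(O)CC=C | intermediate (not isolated)
15 | (4aR,7aR)-4a,7a-dimethyl-1-(prop-2-en-1-yl)hexahydrocyclopenta[c]pyran-3(1H)-one (C1 epimers) | O=C1C[C@@]2(C)CCC[C@@]2(C)C(CC=C)O1 | intermediate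
16 | (4aR,7aR)-4a,7a-dimethyl-1-(3-methylbut-2-en-1-yl)hexahydrocyclopenta[c]pyran-3(1H)-one (C1 epimers) | O=C1C[C@@]2(C)CCC[C@@]2(C)C(CC=C(C)C)O1 | intermediate
17 | (4aR,7aR)-4a,7a-dimethyl-1-(3-methylbut-2-en-1-yl)octahydrocyclopenta[c]pyran-3-ol (C1 and C3 epimers) | OC1C[C@@]2(C)CCC[C@@]2(C)C(CC=C(C)C)O1 | intermediate
18 | 3-bromoprop-1-yne | C#CCBr | starting material
19 | 1-[(1R,2R)-2-(1-hydroxy-4-methylpent-3-en-1-yl)-1,2-dimethylcyclopentyl]pent-4-yn-2-ol (carbinol epimers) | C#CCC(O)C[C@@]1(C)CCC[C@@]1(C)C(O)CC=C(C)C | intermediate
20 | 4-(triethylsilyloxy)-5-{(1R,2R)-1,2-dimethyl-2-[4-methyl-1-(triethylsilyloxy)pent-3-en-1-yl]cyclopentyl}pent-1-yne (carbinol epimers) | C#CCC(O[Si](CC)(CC)CC)C[C@@]1(C)CCC[C@@]1(C)C(CC=C(C)C)O[Si](CC)(CC)CC | intermediate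
21 | 2-hydroxy-3-methylbenzoic acid | Cc1cccc(C(=O)O)c1O | starting material
22 | methyl 2-methoxy-3-methylbenzoate | COC(=O)c1cccc(C)c1OC | intermediate
23 | methyl 2-methoxy-3-methyl-5-(4,4,5,5-tetramethyl-1,3,2-dioxaborolan-2-yl)benzoate | COC(=O)c1cc(B2OC(C)(C)C(C)(C)O2)cc(C)c1OC | intermediate (not isolated)
24 | methyl 5-hydroxy-2-methoxy-3-methylbenzoate | COC(=O)c1cc(O)cc(C)c1OC | intermediate
25 | methyl 5-[(tert-butyldimethylsilyl)oxy]-2-methoxy-3-methylbenzoate | COC(=O)c1cc(O[Si](C)(C)C(C)(C)C)cc(C)c1OC | intermediate
26 | {5-[(tert-butyldimethylsilyl)oxy]-2-methoxy-3-methylphenyl}methanol | COc1c(C)cc(O[Si](C)(C)C(C)(C)C)cc1CO | intermediate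
27 | {5-[(tert-butyldimethylsilyl)oxy]-2-methoxy-3-methylphenyl}methyl methanesulfonate | COc1c(C)cc(O[Si](C)(C)C(C)(C)C)cc1COS(C)(=O)=O | intermediate (not isolated)
28 | tert-butyl[3-(chloromethyl)-4-methoxy-5-methylphenoxy]dimethylsilane | COc1c(C)cc(O[Si](C)(C)C(C)(C)C)cc1CCl | intermediate
29 | trimethylaluminium | C[Al](C)C | starting material
30 | dimethyl[(1E)-2-methyl-4-(triethylsilyloxy)-5-{(1R,2R)-1,2-dimethyl-2-[4-methyl-1-(triethylsilyloxy)pent-3-en-1-yl]cyclopentyl}pent-1-en-1-yl]alumane (carbinol epimers) | C[Al](C)/C=C(\C)CC(O[Si](CC)(CC)CC)C[C@@]1(C)CCC[C@@]1(C)C(CC=C(C)C)O[Si](CC)(CC)CC | intermediate (not isolated)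
31 | tert-butyl{3-[(2E)-6-{(1R,2R)-1,2-dimethyl-2-[4-methyl-1-(triethylsilyloxy)pent-3-en-1-yl]cyclopentyl}-3-methyl-5-(triethylsilyloxy)hex-2-en-1-yl]-4-methoxy-5-methylphenoxy}dimethylsilane (carbinol epimers) | COc1c(C)cc(O[Si](C)(C)C(C)(C)C)cc1C/C=C(\C)CC(O[Si](CC)(CC)CC)C[C@@]1(C)CCC[C@@]1(C)C(CC=C(C)C)O[Si](CC)(CC)CC | intermediate
32 | (4E)-6-{5-[(tert-butyldimethylsilyl)oxy]-2-methoxy-3-methylphenyl}-1-[(1R,2R)-2-(1-hydroxy-4-methylpent-3-en-1-yl)-1,2-dimethylcyclopentyl]-4-methylhex-4-en-2-ol (carbinol epimers) | COc1c(C)cc(O[Si](C)(C)C(C)(C)C)cc1C/C=C(\C)CC(O)C[C@@]1(C)CCC[C@@]1(C)C(O)CC=C(C)C | intermediate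
33 | (4E)-6-{5-[(tert-butyldimethylsilyl)oxy]-2-methoxy-3-methylphenyl}-1-[(1R,2R)-1,2-dimethyl-2-(4-methylpent-3-enoyl)cyclopentyl]-4-methylhex-4-en-2-one | COc1c(C)cc(O[Si](C)(C)C(C)(C)C)cc1C/C=C(\C)CC(=O)C[C@@]1(C)CCC[C@@]1(C)C(=O)CC=C(C)C | intermediate
34 | (4E)-1-[(1R,2R)-1,2-dimethyl-2-(4-methylpent-3-enoyl)cyclopentyl]-6-(5-hydroxy-2-methoxy-3-methylphenyl)-4-methylhex-4-en-2-one | COc1c(C)cc(O)cc1C/C=C(\C)CC(=O)C[C@@]1(C)CCC[C@@]1(C)C(=O)CC=C(C)C | target

## Step count and weak points

Total: 21 steps. Longest linear sequence: 16 steps (steps 1–12, then 18–21). The arene branch (steps 13–17) joins at step 18.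

**Step 18 (key step).**
- What may go wrong: incomplete methylalumination of the alkyne next to a silyloxy-bearing carbon; methyl transfer from residual aluminium reagent to the benzylpalladium intermediate; homocoupling of the benzylic chloride; loss of a triethylsilyl ether to Lewis-acidic aluminium chlorides.
- Fallback: it sets out from 20 and 28 and divides the event into two polarity-reversed steps. After the same methylalumination, the alane is quenched with iodine to give the (E)-alkenyl iodide F1. Chloride 28 is converted by zinc insertion (Zn dust, LiCl, THF) into the benzylzinc chloride F2. Negishi coupling of F1 with F2 under Pd(PPh3)4 forms the same alkene–CH2Ar bond and returns to the route at 31.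

**Step 3.**
- What may go wrong: a slow [3,3] shift onto a fully substituted alkene carbon, leaving time for ketene loss from the ester enolate, C-silylation, or ionisation of the allylic acetate.
- Fallback: it sets out from 2. Eschenmoser–Claisen rearrangement with N,N-dimethylacetamide dimethyl acetal in hot xylene, under neutral conditions, gives the dimethylamide F3. One equivalent of MeLi converts it into the methyl ketone F4. Kinetic deprotonation with LiN(SiMe3)2 and acylation with 2,2,2-trifluoroethyl trifluoroacetate give the trifluoromethyl diketone F5. Detrifluoroacetylative diazo transfer with methanesulfonyl azide and Et3N then gives diazoketone 8, where the route is rejoined; this also avoids diazomethane.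

**Step 6.**
- What may go wrong: proton exchange between the enolate and any unreduced ketone or adventitious proton source, which moves the enolate to the other α-carbon and, through the meso ketone, erodes optical purity; incomplete O-silylation in the presence of LiNH2.
- Fallback: it sets out from 9. The reduction is quenched with NH4Cl to give the meso ketone cis-1,5-dimethylbicyclo[3.3.0]octan-3-one F6. Enantiotopic-group-selective deprotonation with a lithium amide derived from one antipode of bis(1-phenylethyl)amine in the presence of Me3SiCl regenerates 11, where the route is rejoined. The amide antipode is chosen to give 11.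

**Step 11.**
- What may go wrong: attack through the propargylzinc form giving the allenyl carbinol; slow ring-opening of the hindered lactol so that the reagent is consumed by protonation.
- Fallback: it sets out from 17. An indium-mediated Barbier reaction with 3-bromo-1-(trimethylsilyl)prop-1-yne in aqueous THF gives the silylated alkynyl diol F7. In that medium lactols react through their open form, and the silyl group holds the organoindium in its allenyl form. K2CO3 in MeOH removes the alkynyl silyl group and returns to the route at 19.

**Step 19.**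
- What may go wrong: slow cleavage of the neopentyl triethylsilyl ether, so that longer exposure to acid starts to remove the aryl silyl ether or to move the chain alkene toward the arene.
- Fallback: it sets out from 31. Excess nBu4NF removes all three silyl groups to give the triol F8; no ketone is present, so the basic fluoride is harmless. The phenol, the most acidic and least hindered hydroxyl, is then re-silylated with one equivalent of tBuMe2SiCl and imidazole, returning to the route at 32.

## Further compounds

F1 | step 18 | (1E)-1-iodo-2-methyl-4-(triethylsilyloxy)-5-{(1R,2R)-1,2-dimethyl-2-[4-methyl-1-(triethylsilyloxy)pent-3-en-1-yl]cyclopentyl}pent-1-ene | I/C=C(\C)CC(O[Si](CC)(CC)CC)C[C@@]1(C)CCC[C@@]1(C)C(CC=C(C)C)O[Si](CC)(CC)CC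
F2 | step 18 | {5-[(tert-butyldimethylsilyl)oxy]-2-methoxy-3-methylbenzyl}zinc chloride | COc1c(C)cc(O[Si](C)(C)C(C)(C)C)cc1C[Zn]Cl
F3 | step 3 | 2-[(1R)-1,2-dimethylcyclopent-2-en-1-yl]-N,N-dimethylacetamide | CN(C)C(=O)C[C@@]1(C)CCC=C1C
F4 | step 3 | 1-[(1R)-1,2-dimethylcyclopent-2-en-1-yl]propan-2-one | CC(=O)C[C@@]1(C)CCC=C1C
F5 | step 3 | 5-[(1R)-1,2-dimethylcyclopent-2-en-1-yl]-1,1,1-trifluoropentane-2,4-dione | FC(F)(F)C(=O)CC(=O)C[C@@]1(C)CCC=C1C
F6 | step 6 | cis-1,5-dimethylbicyclo[3.3.0]octan-3-one (meso) | O=C1C[C@@]2(C)CCC[C@@]2(C)C1
F7 | step 11 | 1-[(1R,2R)-2-(1-hydroxy-4-methylpent-3-en-1-yl)-1,2-dimethylcyclopentyl]-5-(trimethylsilyl)pent-4-yn-2-ol | C[Si](C)(C)C#CCC(O)C[C@@]1(C)CCC[C@@]1(C)C(O)CC=C(C)C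
F8 | step 19 | (4E)-1-[(1R,2R)-2-(1-hydroxy-4-methylpent-3-en-1-yl)-1,2-dimethylcyclopentyl]-6-(5-hydroxy-2-methoxy-3-methylphenyl)-4-methylhex-4-en-2-ol | COc1c(C)cc(O)cc1C/C=C(\C)CC(O)C[C@@]1(C)CCC[C@@]1(C)C(O)CC=C(C)C
A1 | alternative 1 | butane-2,3-dione | CC(=O)C(C)=O
A2 | alternative 1 | dimethyl 3-oxopentanedioate | COC(=O)CC(=O)CC(=O)OC
A3 | alternative 1 | tetramethyl cis-1,5-dimethyl-3,7-dioxobicyclo[3.3.0]octane-2,4,6,8-tetracarboxylate | COC(=O)C1C(=O)C(C(=O)OC)[C@]2(C)C(C(=O)OC)C(=O)C(C(=O)OC)[C@]12C
A4 | alternative 1 | cis-1,5-dimethylbicyclo[3.3.0]octane-3,7-dione | O=C1C[C@]2(C)CC(=O)C[C@]2(C)C1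
A5 | alternative 1 | cis-1,5-dimethylbicyclo[3.3.0]octan-3-one (meso) | O=C1C[C@@]2(C)CCC[C@@]2(C)C1
A6 | alternative 2 | 2-tert-butyl-6-methyl-4H-1,3-dioxin-4-one (one enantiomer; configuration of the acetal centre not encoded in the SMILES of A6 or A8) | CC(C)(C)C1OC(C)=CC(=O)O1
A7 | alternative 2 | 1,2-dimethylcyclopentene | CC1=C(C)CCC1
A8 | alternative 2 | cis-anti-cis [2+2] photoadduct of A6 and A7 (dioxanone, cyclobutane and cyclopentane rings) | CC(C)(C)C1O[C@]2(C)[C@H](C(=O)O1)[C@@]3(C)CCC[C@@]23C
A9 | alternative 2 | 2-[(1R,2R)-2-acetyl-1,2-dimethylcyclopentyl]acetic acid | OC(=O)C[C@@]1(C)CCC[C@@]1(C)C(C)=O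
A10 | alternative 3 | 2-methylhept-1-en-6-yne | C#CCCCC(C)=C
A11 | alternative 3 | (R)-5-methylbicyclo[3.3.0]oct-1-en-3-one | O=C1C=C2CCC[C@]2(C)C1
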